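## Retrosynthetic overview

- The strategy rests on ring A, a hexasubstituted benzene whose C5, C6, C7 and C8 carry four adjacent oxygens (OH, OMe, OH, OMe) between C4a–C4(=O) and C8a–O1. This C4O4 unit is mapped onto a squaric ester.
- Target 28 is traced back to flavone 24 by hydrogenolysis, O6-methylation, O7-benzylation and tert-butyl ether cleavage. Flavone 24 is traced back to the 4-methoxy-4-(pyranonyl)cyclobutenone 21 by thermal four-to-six ring expansion, which forms C4a–C5.
- Cyclobutenone 21 comes from the C6-lithiated 2-aryl-3-methoxy-4-pyranone 15 and di-tert-butyl squarate 18 (from squaric acid 16); this addition forms C8–C8a.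
- Pyranone 15 comes from furyl carbinol 9 by Achmatowicz ring expansion and a maltol-type epoxy ketone rearrangement. Carbinol 9 comes from furan 7 and aldehyde 6, itself made from 2,5-dimethoxybenzaldehyde 1.
- Ring order: ring B is bought, ring C (the γ-pyrone) is built second, ring A is closed last.

Key step: step 14

Remark on the chemistry: di-tert-butyl squarate is treated as a made compound (two steps from squaric acid). The lactol, acetal and epoxide intermediates 11 to 13 are carried as racemic diastereomer mixtures, because all of their stereocentres vanish in pyranone 14. The target has no stereocentre.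

## Route

Step 1
Reactants: 1 2,5-dimethoxybenzaldehyde
Product: 3 2,5-dimethoxyphenol, via 2,5-dimethoxyphenyl formate 2 (not isolated)
Conditions: mCPBA, CH2Cl2, 0 °C to rt; then K2CO3 (cat.), MeOH, rt
Reagents that add atoms: mCPBA, OOC(=O)c1cccc(Cl)c1
Why: Dakin-type Baeyer–Villiger oxidation, in which the electron-rich aryl group migrates in preference to hydrogen and the aryl formate is methanolysed to the phenol.

Step 2
Reactants: 3 2,5-dimethoxyphenol
Product: 4 1-(benzyloxy)-2,5-dimethoxybenzene
Conditions: BnBr, K2CO3, DMF, rt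
Reagents that add atoms: benzyl bromide, BrCc1ccccc1
Why: Williamson etherification of the phenoxide should proceed cleanly and installs the 4'-O protecting group that lasts to the final step.

Step 3
Reactants: 4 1-(benzyloxy)-2,5-dimethoxybenzene
Product: 6 4-(benzyloxy)-2,5-dimethoxybenzaldehyde, via aryl iminium chloride 5 (not isolated)
Conditions: POCl3, DMF, 0 to 70 °C; then ice-water, rt
Reagents that add atoms: N,N-dimethylformamide, CN(C)C=O; water, O
Why: Vilsmeier–Haack formylation should occur at the position para to the benzyloxy group and ortho to a methoxy group, which is the most activated and least hindered site of this 1,2,4-trialkoxybenzene.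

Step 4
Reactants: 6 4-(benzyloxy)-2,5-dimethoxybenzaldehyde; 7 furan
Product: 9 rac-[4-(benzyloxy)-2,5-dimethoxyphenyl](furan-2-yl)methanol, via 2-lithiofuran 8 (not isolated)
Conditions: 7, n-BuLi, THF, 0 °C; then 6, −78 to 0 °C; H2O quench
Reagents that add atoms: none
Why: α-Lithiation of furan followed by 1,2-addition to the aldehyde should give the carbinol, whose stereocentre is formed as a racemate and is destroyed later.

Step 5
Reactants: 9 rac-[4-(benzyloxy)-2,5-dimethoxyphenyl](furan-2-yl)methanol
Product: 11 2-[4-(benzyloxy)-2,5-dimethoxyphenyl]-6-hydroxy-2H-pyran-3(6H)-one (racemic anomer mixture), via hydroxy oxo enal 10 (not isolated)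
Conditions: VO(acac)2 (cat.), t-BuOOH, CH2Cl2, 0 °C to rt
Reagents that add atoms: tert-butyl hydroperoxide, CC(C)(C)OO
Why: Achmatowicz rearrangement by hydroxyl-directed, vanadium-catalysed furan oxidation, a near-neutral and halogen-free oxidant that should spare the electron-rich arene and the ionisable benzylic carbinol; the C6 centre forms as an anomer mixture of no consequence.

Step 6
Reactants: 11 2-[4-(benzyloxy)-2,5-dimethoxyphenyl]-6-hydroxy-2H-pyran-3(6H)-one
Product: 12 2-[4-(benzyloxy)-2,5-dimethoxyphenyl]-6-methoxy-2H-pyran-3(6H)-one (racemic anomer mixture)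
Conditions: HC(OMe)3, BF3·OEt2 (cat.), Et2O, 0 °C
Reagents that add atoms: trimethyl orthoformate, COC(OC)OC
Why: Acid-catalysed acetalisation through the ring oxocarbenium ion should fix the lactol as its methyl acetal, so that the enone can be epoxidised under basic conditions.

Step 7
Reactants: 12 2-[4-(benzyloxy)-2,5-dimethoxyphenyl]-6-methoxy-2H-pyran-3(6H)-one
Product: 13 4-[4-(benzyloxy)-2,5-dimethoxyphenyl]-2-methoxy-3,7-dioxabicyclo[4.1.0]heptan-5-one (the 4,5-epoxide of 12, racemic diastereomer mixture)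
Conditions: 30% aq H2O2, NaOH (cat.), MeOH, 0 °C
Reagents that add atoms: hydrogen peroxide, OO
Why: Weitz–Scheffer nucleophilic epoxidation of the enone should deliver the epoxy ketone, whose relative configuration does not matter.

Step 8
Reactants: 13 4-[4-(benzyloxy)-2,5-dimethoxyphenyl]-2-methoxy-3,7-dioxabicyclo[4.1.0]heptan-5-one
Product: 14 2-[4-(benzyloxy)-2,5-dimethoxyphenyl]-3-hydroxy-4H-pyran-4-one
Conditions: 1 M aq H2SO4, dioxane, 90 °C
Reagents that add atoms: none
Why: Acid-promoted epoxy ketone rearrangement to the 3,4-dioxo level, loss of methanol from the acetal and enolisation (the maltol-type synthesis of 3-hydroxy-4-pyranones) should give the γ-pyrone with all stereocentres erased.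

Step 9
Reactants: 14 2-[4-(benzyloxy)-2,5-dimethoxyphenyl]-3-hydroxy-4H-pyran-4-one
Product: 15 2-[4-(benzyloxy)-2,5-dimethoxyphenyl]-3-methoxy-4H-pyran-4-one
Conditions: MeI, K2CO3, acetone, reflux
Reagents that add atoms: iodomethane, CI
Why: Williamson O-methylation of the acidic enolic hydroxyl should install the future 3-OMe and remove the only acidic O–H before the metalation.

Step 10
Reactants: 16 squaric acid
Product: 17 squaryl dichloride (3,4-dichlorocyclobut-3-ene-1,2-dione)
Conditions: SOCl2, DMF (cat.), toluene, 80 °C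
Reagents that add atoms: thionyl chloride, O=S(Cl)Cl
Why: Squaric acid is a vinylogous carboxylic acid and should be converted to its vinylogous acid chloride by thionyl chloride under Vilsmeier-type catalysis.

Step 11
Reactants: 17 squaryl dichloride
Product: 18 di-tert-butyl squarate (3,4-di-tert-butoxycyclobut-3-ene-1,2-dione)
Conditions: KOt-Bu (2 equiv), THF, −78 to 0 °C
Reagents that add atoms: potassium tert-butoxide, CC(C)(C)[O-].[K+]
Why: Twofold addition–elimination (vinylogous acyl substitution) of chloride by tert-butoxide should give the diester, whose acid-labile tert-butyl groups will later be removed without touching methyl or benzyl ethers.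

Step 12
Reactants: 15 2-[4-(benzyloxy)-2,5-dimethoxyphenyl]-3-methoxy-4H-pyran-4-one; 18 di-tert-butyl squarate
Product: 20 rac-4-{6-[4-(benzyloxy)-2,5-dimethoxyphenyl]-5-methoxy-4-oxo-4H-pyran-2-yl}-2,3-di-tert-butoxy-4-hydroxycyclobut-2-en-1-one, via 6-lithiopyranone 19 (not isolated)
Conditions: LiTMP (from 2,2,6,6-tetramethylpiperidine and n-BuLi), THF, −78 °C; then 18, −78 °C; aq NH4Cl
Reagents that add atoms: none
Why: Proposed new method: C6–H of 15 should be the most acidic C–H because the sp2 carbanion lies next to the ring oxygen in an electron-poor ring, so the hindered, non-nucleophilic LiTMP should remove it at −78 °C in preference to C5–H or the arene, and the alkenyllithium 19 should then add 1,2 to one squarate carbonyl to form the future C8–C8a bond and a racemic quaternary carbinol; the closest known reactions are C2 lithiation of chromones with hindered lithium amides and 1,2-addition of alkenyl- and heteroaryllithiums to dialkyl squarates.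

Step 13
Reactants: 20 rac-4-{6-[4-(benzyloxy)-2,5-dimethoxyphenyl]-5-methoxy-4-oxo-4H-pyran-2-yl}-2,3-di-tert-butoxy-4-hydroxycyclobut-2-en-1-one
Product: 21 rac-4-{6-[4-(benzyloxy)-2,5-dimethoxyphenyl]-5-methoxy-4-oxo-4H-pyran-2-yl}-2,3-di-tert-butoxy-4-methoxycyclobut-2-en-1-one
Conditions: MeI, Ag2O, MeCN, rt, dark
Reagents that add atoms: iodomethane, CI
Why: Purdie methylation under neutral conditions should etherify the tertiary hydroxyl without base-induced opening of the hydroxycyclobutenone and without O-alkylating the pyranone carbonyl, as a stronger methylating agent might.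

Step 14
Reactants: 21 rac-4-{6-[4-(benzyloxy)-2,5-dimethoxyphenyl]-5-methoxy-4-oxo-4H-pyran-2-yl}-2,3-di-tert-butoxy-4-methoxycyclobut-2-en-1-one
Product: 24 4'-(benzyloxy)-6,7-di-tert-butoxy-5-hydroxy-3,8,2',5'-tetramethoxyflavone, via vinylketene 22 (not isolated), via 4aH-dienone 23 (not isolated)
Conditions: toluene (degassed), 110 °C
Reagents that add atoms: none
Why: Proposed new method: on heating, the C1–C4 bond of the cyclobutenone breaks in a conrotatory 4π electrocyclic opening to the (Z)-vinylketene 22, the ketene carbon then bonds to pyranone C5 in a 6π electrocyclisation to the 4aH-dienone 23, and a proton shift from C4a to the new C5 oxygen gives the phenol. The closest known reaction type is the Moore ring expansion of 4-alkenyl- and 4-aryl-4-alkoxycyclobutenones made from squaric esters, which gives tetraoxygenated phenols; the C5=C6 bond of a 4-pyranone has not served as the 2π partner, but C5 is the β-carbon of an enol ether in a ring with little aromatic stabilisation to lose, so it should match the electrophilic ketene carbon. Ring A is the only ring closed, in the 6π-electrocyclic mode, through the new C4a–C5 bond, while C8–C8a was already made in step 12. No lasting stereocentre is created, since the quaternary carbon of 21 and C4a of 23 both become aromatic carbons. The selectivity required is inward rotation of the pyranonyl group during ring opening, so that the ketene ends up cis to C5=C6, and the geminal 4-methoxy donor secures it by rotating outward; closure can only occur at C5, the single carbon next to the point of attachment. The step itself places the 8-OMe and the free, chelated 5-OH, and 110 °C is chosen so that the tert-butyl ethers should not shed isobutene.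

Step 15
Reactants: 24 4'-(benzyloxy)-6,7-di-tert-butoxy-5-hydroxy-3,8,2',5'-tetramethoxyflavone
Product: 25 4'-(benzyloxy)-5,6,7-trihydroxy-3,8,2',5'-tetramethoxyflavone
Conditions: TFA, CH2Cl2, 0 °C, argon
Reagents that add atoms: none
Why: Acid-mediated cleavage of aryl tert-butyl ethers by loss of the tert-butyl cation as isobutene should free O6 and O7, while methyl and benzyl ethers are stable to cold trifluoroacetic acid.

Step 16
Reactants: 25 4'-(benzyloxy)-5,6,7-trihydroxy-3,8,2',5'-tetramethoxyflavone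
Product: 26 4',7-bis(benzyloxy)-5,6-dihydroxy-3,8,2',5'-tetramethoxyflavone
Conditions: BnBr (1 equiv), K2CO3 (1 equiv), DMF, rt, argon
Reagents that add atoms: benzyl bromide, BrCc1ccccc1
Why: Regioselective Williamson alkylation should take place at the 7-hydroxyl, the most acidic one because its phenoxide is conjugated with the C4 carbonyl, while 6-OH is less acidic and 5-OH is held in a hydrogen bond.

Step 17
Reactants: 26 4',7-bis(benzyloxy)-5,6-dihydroxy-3,8,2',5'-tetramethoxyflavone
Product: 27 4',7-bis(benzyloxy)-5-hydroxy-3,6,8,2',5'-pentamethoxyflavone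
Conditions: MeI (1.2 equiv), K2CO3, acetone, rt to 40 °C
Reagents that add atoms: iodomethane, CI
Why: Williamson methylation should occur at the free 6-hydroxyl only, because the 5-hydroxyl is deactivated by its hydrogen bond to the C4 carbonyl.

Step 18
Reactants: 27 4',7-bis(benzyloxy)-5-hydroxy-3,6,8,2',5'-pentamethoxyflavone
Product: 28 5,7,4'-trihydroxy-3,6,8,2',5'-pentamethoxyflavone
Conditions: H2 (1 atm), Pd/C, EtOAc/MeOH, rt
Reagents that add atoms: none
Why: Catalytic hydrogenolysis should cleave both benzyl aryl ethers, while the tetrasubstituted, conjugated C2=C3 bond of the flavone should not be reduced under these mild conditions.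

## Compound list

1 | 2,5-dimethoxybenzaldehyde | COc1ccc(OC)c(C=O)c1 | starting material
2 | 2,5-dimethoxyphenyl formate | COc1ccc(OC)c(OC=O)c1 | intermediate (not isolated)
3 | 2,5-dimethoxyphenol | COc1ccc(OC)c(O)c1 | intermediate
4 | 1-(benzyloxy)-2,5-dimethoxybenzene | COc1ccc(OC)c(OCc2ccccc2)c1 | intermediate
5 | [4-(benzyloxy)-2,5-dimethoxybenzylidene]dimethyliminium chloride | COc1cc(C=[N+](C)C)c(OC)cc1OCc1ccccc1.[Cl-] | intermediate (not isolated)
6 | 4-(benzyloxy)-2,5-dimethoxybenzaldehyde | COc1cc(C=O)c(OC)cc1OCc1ccccc1 | intermediate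
7 | furan | c1ccoc1 | starting material
8 | 2-lithiofuran | [Li]c1ccco1 | intermediate (not isolated)
9 | rac-[4-(benzyloxy)-2,5-dimethoxyphenyl](furan-2-yl)methanol | COc1cc(C(O)c2ccco2)c(OC)cc1OCc1ccccc1 | intermediate
10 | rac-(2Z)-5-[4-(benzyloxy)-2,5-dimethoxyphenyl]-5-hydroxy-4-oxopent-2-enal | O=C/C=C\C(=O)C(O)c1cc(OC)c(OCc2ccccc2)cc1OC | intermediate (not isolated)
11 | 2-[4-(benzyloxy)-2,5-dimethoxyphenyl]-6-hydroxy-2H-pyran-3(6H)-one (racemic, anomer mixture) | O=C1C=CC(O)OC1c1cc(OC)c(OCc2ccccc2)cc1OC | intermediate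
12 | 2-[4-(benzyloxy)-2,5-dimethoxyphenyl]-6-methoxy-2H-pyran-3(6H)-one (racemic, anomer mixture) | O=C1C=CC(OC)OC1c1cc(OC)c(OCc2ccccc2)cc1OC | intermediate
13 | 4-[4-(benzyloxy)-2,5-dimethoxyphenyl]-2-methoxy-3,7-dioxabicyclo[4.1.0]heptan-5-one (racemic, diastereomer mixture) | O=C1C2OC2C(OC)OC1c1cc(OC)c(OCc2ccccc2)cc1OC | intermediate
14 | 2-[4-(benzyloxy)-2,5-dimethoxyphenyl]-3-hydroxy-4H-pyran-4-one | COc1cc(-c2occc(=O)c2O)c(OC)cc1OCc1ccccc1 | intermediate
15 | 2-[4-(benzyloxy)-2,5-dimethoxyphenyl]-3-methoxy-4H-pyran-4-one | COc1cc(-c2occc(=O)c2OC)c(OC)cc1OCc1ccccc1 | intermediate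
16 | squaric acid (3,4-dihydroxycyclobut-3-ene-1,2-dione) | OC1=C(O)C(=O)C1=O | starting material
17 | squaryl dichloride (3,4-dichlorocyclobut-3-ene-1,2-dione) | ClC1=C(Cl)C(=O)C1=O | intermediate
18 | di-tert-butyl squarate (3,4-di-tert-butoxycyclobut-3-ene-1,2-dione) | CC(C)(C)OC1=C(OC(C)(C)C)C(=O)C1=O | intermediate
19 | 2-[4-(benzyloxy)-2,5-dimethoxyphenyl]-6-lithio-3-methoxy-4H-pyran-4-one | COc1cc(-c2oc([Li])cc(=O)c2OC)c(OC)cc1OCc1ccccc1 | intermediate (not isolated)
20 | rac-4-{6-[4-(benzyloxy)-2,5-dimethoxyphenyl]-5-methoxy-4-oxo-4H-pyran-2-yl}-2,3-di-tert-butoxy-4-hydroxycyclobut-2-en-1-one | OC1(c2cc(=O)c(OC)c(-c3cc(OC)c(OCc4ccccc4)cc3OC)o2)C(OC(C)(C)C)=C(OC(C)(C)C)C1=O | intermediate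
21 | rac-4-{6-[4-(benzyloxy)-2,5-dimethoxyphenyl]-5-methoxy-4-oxo-4H-pyran-2-yl}-2,3-di-tert-butoxy-4-methoxycyclobut-2-en-1-one | COC1(c2cc(=O)c(OC)c(-c3cc(OC)c(OCc4ccccc4)cc3OC)o2)C(OC(C)(C)C)=C(OC(C)(C)C)C1=O | intermediate
22 | (3Z)-4-{6-[4-(benzyloxy)-2,5-dimethoxyphenyl]-5-methoxy-4-oxo-4H-pyran-2-yl}-2,3-di-tert-butoxy-4-methoxybuta-1,3-dien-1-one (vinylketene, pyranonyl cis to the ketene carbon) | O=C=C(OC(C)(C)C)/C(OC(C)(C)C)=C(OC)\c1cc(=O)c(OC)c(-c2cc(OC)c(OCc3ccccc3)cc2OC)o1 | intermediate (not isolated)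
23 | rac-2-[4-(benzyloxy)-2,5-dimethoxyphenyl]-6,7-di-tert-butoxy-3,8-dimethoxy-4aH-chromene-4,5-dione | COC1=C2OC(-c3cc(OC)c(OCc4ccccc4)cc3OC)=C(OC)C(=O)C2C(=O)C(OC(C)(C)C)=C1OC(C)(C)C | intermediate (not isolated)
24 | 4'-(benzyloxy)-6,7-di-tert-butoxy-5-hydroxy-3,8,2',5'-tetramethoxyflavone | COc1cc(-c2oc3c(OC)c(OC(C)(C)C)c(OC(C)(C)C)c(O)c3c(=O)c2OC)c(OC)cc1OCc1ccccc1 | intermediate
25 | 4'-(benzyloxy)-5,6,7-trihydroxy-3,8,2',5'-tetramethoxyflavone | COc1cc(-c2oc3c(OC)c(O)c(O)c(O)c3c(=O)c2OC)c(OC)cc1OCc1ccccc1 | intermediate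
26 | 4',7-bis(benzyloxy)-5,6-dihydroxy-3,8,2',5'-tetramethoxyflavone | COc1cc(-c2oc3c(OC)c(OCc4ccccc4)c(O)c(O)c3c(=O)c2OC)c(OC)cc1OCc1ccccc1 | intermediate
27 | 4',7-bis(benzyloxy)-5-hydroxy-3,6,8,2',5'-pentamethoxyflavone | COc1cc(-c2oc3c(OC)c(OCc4ccccc4)c(OC)c(O)c3c(=O)c2OC)c(OC)cc1OCc1ccccc1 | intermediate
28 | 5,7,4'-trihydroxy-3,6,8,2',5'-pentamethoxyflavone | COc1cc(-c2oc3c(OC)c(O)c(OC)c(O)c3c(=O)c2OC)c(OC)cc1O | target

## Step count and risks

Total step count: 18. Longest linear sequence: 16 steps (steps 1 to 9 and 12 to 18); the squarate branch (steps 10 and 11) joins at step 12.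

**Step 12 (C6 lithiation and squarate addition).** The deprotonation may occur at C5 or on ring B instead of C6, or the lithiated pyranone may add in conjugate fashion to a second pyranone molecule before it meets the squarate. The fallback uses classical flavone chemistry, sets out from aldehyde 6 and comes back to the route at 27.
- Pinnick oxidation of 6 (NaClO2, NaH2PO4, 2-methyl-2-butene, t-BuOH/H2O) would give 4-(benzyloxy)-2,5-dimethoxybenzoic acid F1.
- Half an equivalent of DCC in CH2Cl2 would convert it into 4-(benzyloxy)-2,5-dimethoxybenzoic anhydride F2.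
- Houben–Hoesch acylation of purchased phloroglucinol with methoxyacetonitrile (ZnCl2, HCl, Et2O; then hot water) would give 2-methoxy-1-(2,4,6-trihydroxyphenyl)ethan-1-one F3.
- Allan–Robinson condensation of F3 with F2 and the potassium salt of F1 at about 170 °C, followed by saponification of the O-aroyl groups (KOH, aq MeOH), should give 4'-(benzyloxy)-5,7-dihydroxy-3,2',5'-trimethoxyflavone F4.
- Twofold bromination of the phloroglucinol-type ring A (NBS, 2 equiv, DMF, 0 °C) should give 4'-(benzyloxy)-6,8-dibromo-5,7-dihydroxy-3,2',5'-trimethoxyflavone F5.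
- Benzylation of the acidic 7-hydroxyl (BnBr, K2CO3, acetone) should give 4',7-bis(benzyloxy)-6,8-dibromo-5-hydroxy-3,2',5'-trimethoxyflavone F6.
- Ullmann-type methoxylation (NaOMe, CuBr, DMF/MeOH, 110 °C) should replace both bromines and deliver 27.

**Step 14 (ring expansion).** The tert-butyl enol ethers may lose isobutene before the four-membered ring opens, the pyranonyl group may rotate outward so that the ketene cannot reach C5, or the ketene may be consumed by other pathways. The fallback builds a symmetric, fully oxygenated ring A first and closes ring C last; it sets out from aldehyde 6 and comes back at 27.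
- Purchased 2,6-dimethoxyphenol would be benzylated (BnBr, K2CO3, DMF) to 2-(benzyloxy)-1,3-dimethoxybenzene F7.
- Dibromination (NBS, 2 equiv, MeCN) should give 3-(benzyloxy)-1,5-dibromo-2,4-dimethoxybenzene F8.
- Palladium-catalysed hydroxylation (Pd2(dba)3, tBuXPhos, KOH, dioxane/H2O, 100 °C) should give 5-(benzyloxy)-4,6-dimethoxybenzene-1,3-diol F9.
- Houben–Hoesch acylation with methoxyacetonitrile (ZnCl2, HCl, Et2O; then hot water) at the only free position flanked by both hydroxyls should give 1-[4-(benzyloxy)-2,6-dihydroxy-3,5-dimethoxyphenyl]-2-methoxyethan-1-one F10.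
- Claisen–Schmidt condensation of F10 with 6 (KOH, EtOH) should give (2Z)-1-[4-(benzyloxy)-2,6-dihydroxy-3,5-dimethoxyphenyl]-3-[4-(benzyloxy)-2,5-dimethoxyphenyl]-2-methoxyprop-2-en-1-one F11.
- Oxidative cyclisation (I2 cat., DMSO, 120 °C) onto either of the two equivalent ortho hydroxyls should give 27 as a single regioisomer.

**Step 8 (epoxy ketone rearrangement).** Acid may ionise the benzylic C2–O1 bond, which is activated by the trialkoxyphenyl group, and open the ring before the epoxide rearranges, or the epoxide may open in the wrong direction. The fallback attaches ring B to a preformed pyranone by cross-coupling; it sets out from 4 and comes back at 15, bypassing steps 3 to 9.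
- Bromination of 4 (NBS, MeCN, 0 °C) should give 1-(benzyloxy)-4-bromo-2,5-dimethoxybenzene F12.
- Bromine–lithium exchange and borylation (n-BuLi, THF, −78 °C; B(OiPr)3; aq HCl) should give [4-(benzyloxy)-2,5-dimethoxyphenyl]boronic acid F13.
- Purchased 3-hydroxy-4H-pyran-4-one would be iodinated next to the enolic hydroxyl (I2, aq Na2CO3), as is practised on kojic acid, to give 3-hydroxy-2-iodo-4H-pyran-4-one F14.
- O-Methylation (MeI, K2CO3, acetone) would give 2-iodo-3-methoxy-4H-pyran-4-one F15.
- Suzuki–Miyaura coupling of F15 with F13 (Pd(PPh3)4, K2CO3, dioxane/H2O, 80 °C) should give 15.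

## Further compounds

F1 | step 12 | 4-(benzyloxy)-2,5-dimethoxybenzoic acid | COc1cc(C(=O)O)c(OC)cc1OCc1ccccc1
F2 | step 12 | 4-(benzyloxy)-2,5-dimethoxybenzoic anhydride | COc1cc(C(=O)OC(=O)c2cc(OC)c(OCc3ccccc3)cc2OC)c(OC)cc1OCc1ccccc1
F3 | step 12 | 2-methoxy-1-(2,4,6-trihydroxyphenyl)ethan-1-one | COCC(=O)c1c(O)cc(O)cc1O
F4 | step 12 | 4'-(benzyloxy)-5,7-dihydroxy-3,2',5'-trimethoxyflavone | COc1cc(-c2oc3cc(O)cc(O)c3c(=O)c2OC)c(OC)cc1OCc1ccccc1
F5 | step 12 | 4'-(benzyloxy)-6,8-dibromo-5,7-dihydroxy-3,2',5'-trimethoxyflavone | COc1cc(-c2oc3c(Br)c(O)c(Br)c(O)c3c(=O)c2OC)c(OC)cc1OCc1ccccc1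
F6 | step 12 | 4',7-bis(benzyloxy)-6,8-dibromo-5-hydroxy-3,2',5'-trimethoxyflavone | COc1cc(-c2oc3c(Br)c(OCc4ccccc4)c(Br)c(O)c3c(=O)c2OC)c(OC)cc1OCc1ccccc1
F7 | step 14 | 2-(benzyloxy)-1,3-dimethoxybenzene | COc1cccc(OC)c1OCc1ccccc1
F8 | step 14 | 3-(benzyloxy)-1,5-dibromo-2,4-dimethoxybenzene | COc1c(Br)cc(Br)c(OC)c1OCc1ccccc1
F9 | step 14 | 5-(benzyloxy)-4,6-dimethoxybenzene-1,3-diol | COc1c(O)cc(O)c(OC)c1OCc1ccccc1
F10 | step 14 | 1-[4-(benzyloxy)-2,6-dihydroxy-3,5-dimethoxyphenyl]-2-methoxyethan-1-one | COCC(=O)c1c(O)c(OC)c(OCc2ccccc2)c(OC)c1O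
F11 | step 14 | (2Z)-1-[4-(benzyloxy)-2,6-dihydroxy-3,5-dimethoxyphenyl]-3-[4-(benzyloxy)-2,5-dimethoxyphenyl]-2-methoxyprop-2-en-1-one | CO/C(=C\c1cc(OC)c(OCc2ccccc2)cc1OC)C(=O)c1c(O)c(OC)c(OCc2ccccc2)c(OC)c1O
F12 | step 8 | 1-(benzyloxy)-4-bromo-2,5-dimethoxybenzene | COc1cc(Br)c(OC)cc1OCc1ccccc1
F13 | step 8 | [4-(benzyloxy)-2,5-dimethoxyphenyl]boronic acid | COc1cc(B(O)O)c(OC)cc1OCc1ccccc1
F14 | step 8 | 3-hydroxy-2-iodo-4H-pyran-4-one | O=c1ccoc(I)c1O
F15 | step 8 | 2-iodo-3-methoxy-4H-pyran-4-one | COc1c(I)occc1=O
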